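## Structural features

The target joins three parts at one benzylic methine, C9': a hexasubstituted benzene ring (2,4,6-trihydroxybenzene-1,3-dicarbaldehyde, bonded through its C5), an isobutyl group, and C1 of a trans-fused decalin of the eudesmane type. Eudesmane locants are used throughout: ring A is C1–C5 plus C10, ring B is C5–C10, C14 is the methyl on C10, C15 the methyl on C4, C11 the carbinol carbon on C7, and C10' the CH2 next to C9'. The decalin carries the angular methyl on the quaternary C10, a tertiary carbinol at C4 and a 2-hydroxyprop-2-yl group on C7. C9', C1, C10, C5 and C4 form an unbroken chain of five stereocentres; C7 is remote and equatorial. The C1 substituent is trans to C14 (axial on ring A) and the 4-hydroxyl is cis to C14 (axial), so both look like products of attack anti to the angular methyl, not of anti addition across a germacradiene. The fragile groups are the free diformylphloroglucinol (acidic, chelating, a quinone methide precursor), the two aryl aldehydes (no late organometallic step) and the two tertiary alcohols (no strong acid). The real difficulty is the C1–C9' bond, between a ring methine next to the quaternary C10 and a methine next to a doubly ortho-substituted arene, together with the C1/C9' configuration. The key step exploits two features: C9' is ortho/para to three ring oxygens, so a cation can be made at C9' twice in succession from the aldehyde oxidation level; and C1 is γ to the C4 oxygen, which makes C1 nucleophilic through a 2-silyloxy-1,3-diene in ring A.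

## Logic of the disconnections

**24 to 23.** No skeletal bond is cut; the three phenolic O–H bonds become O–CH3. The free triphenol dialdehyde cannot be carried through organolithium chemistry. The forward step must cleave three methyl ethers without acid, because of the two tertiary carbinols.

**23 to 21.** The two aryl C–CHO bonds are cut. Aldehydes would not survive the methyl addition at C4 and would weaken cation stabilisation at C9'. This reduces the arene to a 2,4,6-trimethoxyphenyl group. The forward step needs a regiospecific double formylation under basic conditions; each free ring position lies between two methoxy groups.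

**21 to 20.** The C4–C15 bond is cut. The axial carbinol cis to C14 is the product of equatorial attack on a 4-ketone, and the same C4 oxygen serves the key step. The forward step needs 1,2-addition without enolisation toward C5.

**20 to 19.** No skeletal bond is cut; hydrogen is removed across C2–C3 and across the terminal carbons of the side chain. This exposes the enone in which ring A leaves the key step and a 2-methylallyl group as a nucleophilic isobutyl surrogate. The forward step is a hydrogenation that creates no stereocentre.

**19 to 13 + 15 + 16 (key).** C1–C9' and C9'–C10' are cut, leaving a 1,1-dielectrophile at C9' (15), a C1 nucleophile (13) and an isobutyl surrogate (16). The most hindered bond and both stereocentres next to it are made in one flask from three simple pieces. In one sentence: an aryl aldehyde acetal serves as a geminal dication at C9', attacked first by C1 of the ring A silyloxy diene and then, after re-ionisation of the benzylic ether, by an allylsilane. The forward step needs γ-selective attack anti to C14 and a face-selective capture of the planar C9' cation.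

**13 to 12, and 15 to 14.** No skeletal bond is cut. 13 is the through-conjugated silyl dienol ether of 12, and 15 is the dimethyl acetal of commercial 14. The demand on 12 is enolisation toward C1, not C5.

**12 to 10 to 9.** No C–C bond is cut; the enone is transposed. 12 (C4 carbonyl, C2=C3) comes from an enone that has its carbonyl at C3 and an enol ether oxygen already on C4. The C3 oxygen leaves as a hydrazone-derived vinyl anion and the C4 enol ether is hydrolysed. This puts the oxygen where the annulation cannot put it directly. The demand is deprotonation at C2, and a trans ring fusion set by equilibration at C5.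

**9 to 8 to 3 + 5.** C4–C5 (aldol condensation) and C1–C10 (Michael addition) are cut. Ring A is reduced to a four-carbon vinyl ketone that already carries the future C4 oxygen as a methoxy group. The Michael step must create C10 with the new chain trans to the C7 substituent, against the ring's own preference, so a chiral amine auxiliary is needed.

**5 to 4, and 3 to 2 to 1.** 5 comes from a commercial amide by cutting the acyl–vinyl bond. 3 comes from 1 by adding water across the isopropenyl group and hydrogen across the enone. C7 is bought with 1.

## Other disconnections considered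

**Alternative 1:** (the first that comes to mind) cut the C9'–aryl bond. 2,4,6-Trimethoxyphenyllithium would add to the axial 1-(3-methylbutanoyl) ketone A1 to give the tertiary benzylic carbinol A2, followed by ionic hydrogenation. Grounds for rejecting it:
- In the cation from A2 the same conformational lock operates as in the chosen route, but hydride is now the last nucleophile. It should enter anti to C10 and place H where the chosen route places C10', giving the (9'R) epimer.
- A1 needs its own anti-to-methyl C–C bond at C1 (conjugate addition to a 1-en-3-one, then moving oxygen from C3 to C4), at least four further steps.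
- A doubly ortho-substituted aryllithium adding to a ketone whose α-carbon sits next to C10 is prone to enolisation, and the acid of the ionic hydrogenation threatens both tertiary alcohols.

**Alternative 2:** (biomimetic) cut C1–C9' and C5–C10. The quinone methide A4, from 2,4,6-trihydroxyisophthalaldehyde and 3-methylbutanal, would be attacked by the C1=C10 bond of the germacradienol A3; transannular closure by C4=C5 and capture by water would give A5. Grounds for rejecting it:
- Anti addition across two E double bonds is stereospecific. It places the C1 substituent cis to C14 and the 4-hydroxyl trans to C14, so A5 would be the C1,C4-bis-epimer of the target. The mismatch is structural, not a matter of conditions.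
- A3 is thermally labile (Cope rearrangement) and needs a macrocyclisation of its own.
- Chroman formation by [4+2] addition of A4 would compete.

**Alternative 3:** cut C1–C10 and C4–C5 by a Diels–Alder reaction of ent-1, (R)-carvone, as dienophile with diene A6, giving A7. Addition anti to the isopropenyl group and endo should set C10 and C1 correctly in one step. Grounds for rejecting it:
- Suprafacial addition forces a cis ring fusion, the C5 epimer.
- A7 keeps a carbonyl at C9 and has no oxygen at C4. Repair needs deoxygenation at C9, allylic oxidation at C4 in competition with the tertiary allylic C1–H, and equilibration at C5: at least five steps of uncertain regiochemistry.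
- The chosen route takes the C4 oxygen from the annulation reagent and the trans fusion from thermodynamics.

Key step: step 10

Assumption: the target is taken exactly as drawn, (1S,4R,5S,7S,10R,9'S) in eudesmane locants, and 1-methoxybut-3-en-2-one is made fresh (step 3) because it polymerises on storage.

## Steps

Step 1
Reactants: 1 (S)-(+)-carvone
Product: 2 (2S,5S)-2-methyl-5-(prop-1-en-2-yl)cyclohexan-1-one (trans-dihydrocarvone, with some C2 epimer)
Conditions: LiBH(s-Bu)3, THF, −78 °C; aq. NH4Cl
Reagents that add atoms: none
Why: Conjugate reduction of a β-unsubstituted cyclohexenone by a bulky trialkylborohydride, then protonation of the enolate; the carvone stereocentre is untouched and the C2 epimer mixture is erased in step 4.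

Step 2
Reactants: 2 (2S,5S)-2-methyl-5-(prop-1-en-2-yl)cyclohexan-1-one
Product: 3 (2S,5S)-5-(2-hydroxypropan-2-yl)-2-methylcyclohexan-1-one
Conditions: Co(acac)2 (cat.), PhSiH3, O2 (1 atm), THF, rt
Reagents that add atoms: dioxygen O=O
Why: Mukaiyama hydration: hydrogen-atom transfer to the 1,1-disubstituted alkene gives the tertiary radical, which is trapped by O2 and reduced to the Markovnikov alcohol; the ketone and the ring stereocentres are not involved.

Step 3
Reactants: 4 N,2-dimethoxy-N-methylacetamide
Product: 5 1-methoxybut-3-en-2-one
Conditions: CH2=CHMgBr, THF, −78 to 0 °C; inverse quench into cold 2 M HCl; used at once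
Reagents that add atoms: vinylmagnesium bromide C=C[Mg]Br
Why: Weinreb ketone synthesis; the chelated tetrahedral intermediate prevents over-addition, and the cold acidic inverse quench protonates the released N,O-dimethylhydroxylamine before it can add to the enone.

Step 4
Reactants: 3 (2S,5S)-5-(2-hydroxypropan-2-yl)-2-methylcyclohexan-1-one; 5 1-methoxybut-3-en-2-one
Product: 8 (2R,5S)-5-(2-hydroxypropan-2-yl)-2-(4-methoxy-3-oxobutyl)-2-methylcyclohexan-1-one, via ketimine 6 (not isolated), via Michael adduct imine 7 (not isolated)
Conditions: (S)-1-phenylethylamine, p-TsOH (cat.), toluene, reflux, Dean–Stark; then 5, THF, 40 °C; then 10% aq. AcOH, rt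
Reagents that add atoms: water O
Why: Chiral-imine Michael addition: the more substituted secondary enamine tautomer of 6 adds to the vinyl ketone through a chair-like aza-ene transition state on the face anti to the phenyl group of the auxiliary. This should create the quaternary C10 as (R), with the new chain trans to the C7 substituent, the auxiliary overriding the ring's axial-attack preference (the enantiomeric pairing is the established entry to the natural α-cyperone series). Hydrolysis returns the amine.

Step 5
Reactants: 8 (2R,5S)-5-(2-hydroxypropan-2-yl)-2-(4-methoxy-3-oxobutyl)-2-methylcyclohexan-1-one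
Product: 9 (4aR,7S)-7-(2-hydroxypropan-2-yl)-1-methoxy-4a-methyl-4,4a,5,6,7,8-hexahydronaphthalen-2(3H)-one
Conditions: NaOMe, MeOH, 0 to 50 °C
Reagents that add atoms: none
Why: Second stage of a Robinson annulation: the more acidic methoxymethylene carbon (C4) adds to the ring carbonyl (C5) in a six-membered aldol and dehydration gives the α-methoxy enone; neither C7 nor C10 can epimerise.

Step 6
Reactants: 9 (4aR,7S)-7-(2-hydroxypropan-2-yl)-1-methoxy-4a-methyl-4,4a,5,6,7,8-hexahydronaphthalen-2(3H)-one
Product: 10 4-methylbenzenesulfonohydrazone of 9 at C3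
Conditions: TsNHNH2, AcOH (cat.), EtOH, 50 °C
Reagents that add atoms: 4-methylbenzenesulfonohydrazide Cc1ccc(cc1)S(=O)(=O)NN
Why: Acid-catalysed condensation of the C3 ketone to the tosylhydrazone; the sulfonamide nitrogen should sit anti to the substituted C4 and so syn to C2, which prepares the regiochemistry of step 7.

Step 7
Reactants: 10 4-methylbenzenesulfonohydrazone of 9
Product: 12 (5S,7S,10R)-11-hydroxy-15-noreudesm-2-en-4-one (trans-fused), via methoxy diene 11 (not isolated)
Conditions: LiN(i-Pr)2 (4.5 equiv), THF, −78 to 0 °C; H2O; then 1 M HCl, THF, rt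
Reagents that add atoms: water O
Why: Shapiro reaction: deprotonation at N–H and at C2, loss of sulfinate and N2, and protonation of the C3 vinyllithium give the 2-methoxy-1,3-diene 11; acid hydrolysis of its enol ether, with protonation at C5, releases the transposed enone. C5 is set thermodynamically: the epimers equilibrate through the enol to the trans-fused ketone, in which the axial C14 methyl has one syn-axial hydrogen fewer.

Step 8
Reactants: 12 (5S,7S,10R)-11-hydroxy-15-noreudesm-2-en-4-one
Product: 13 (5S,7S,10R)-4,11-bis(trimethylsilyloxy)-15-noreudesma-1,3-diene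
Conditions: TMSOTf (2.5 equiv), Et3N (3 equiv), CH2Cl2, 0 °C to rt (equilibrating)
Reagents that add atoms: trimethylsilyl trifluoromethanesulfonate C[Si](C)(C)OS(=O)(=O)C(F)(F)F
Why: Soft enolisation under equilibrating conditions (reversible C-protonation by the ammonium triflate) should favour the through-conjugated dienol ether by loss of H1 over the cross-conjugated isomer with a tetrasubstituted ring-fusion double bond; the tertiary alcohol is silylated in the same operation and no stereocentre is touched.

Step 9
Reactants: 14 2,4,6-trimethoxybenzaldehyde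
Product: 15 2-(dimethoxymethyl)-1,3,5-trimethoxybenzene
Conditions: HC(OMe)3, MeOH, p-TsOH (cat.), rt; NaOMe quench
Reagents that add atoms: trimethyl orthoformate COC(OC)OC
Why: Acid-catalysed acetalisation driven by the orthoformate as water scavenger; the electron-rich acetal is kept basic until use.

Step 10
Reactants: 13 (5S,7S,10R)-4,11-bis(trimethylsilyloxy)-15-noreudesma-1,3-diene; 15 2-(dimethoxymethyl)-1,3,5-trimethoxybenzene; 16 trimethyl(2-methylprop-2-en-1-yl)silane
Product: 19 (1S,5S,7S,10R)-11-hydroxy-1-[(1S)-3-methyl-1-(2,4,6-trimethoxyphenyl)but-3-en-1-yl]-15-noreudesm-2-en-4-one, via benzylic methyl ether 17 (not isolated), via silyl ether 18 (not isolated)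
Conditions: 15 (1.2 equiv), TMSOTf (0.2 equiv), 2,6-di-tert-butyl-4-methylpyridine, CH2Cl2, −78 °C, slow addition of 13; then 16 (4 equiv), TMSOTf (0.3 equiv), −78 to −30 °C; aq. NaHCO3; then 1 M HCl, THF, 0 °C
Reagents that add atoms: none
Why: TMSOTf ionises 15 to the aryl-stabilised methoxycarbenium ion, which 13 attacks through its γ-carbon C1 (vinylogous Mukaiyama addition to an acetal, the closest known reaction type for the first bond), restoring the C2=C3–C4=O enone and giving methyl ether 17 as both C9' epimers. The same Lewis acid then ionises the benzylic ether of 17 to a planar secondary cation, which 16 captures through its CH2 terminus with loss of silicon (Hosomi–Sakurai substitution of an electron-rich benzylic ether by the SN1 path), so the acetal carbon is used twice as electrophile and becomes C9'. No ring is closed; two C–C bonds (C1–C9' and C9'–C10') and two stereocentres are formed. C1: the electrophile adds to the diene face anti to the pseudo-axial C14 methyl on the adjacent C10, which puts the new substituent trans to C14. C9': both epimers of 17 converge on one cation, in which 1,3-allylic strain with the ortho methoxy group holds H1 in the cation plane, and 16 enters anti to the quaternary C10 and syn to the sp2 C2, which corresponds to (9'S). Selectivities needed: γ over α attack of 13 (largest HOMO coefficient at C1, soft cationic electrophile); one dienol ether per acetal (13 is limiting and consumed at −78 °C before 16 is added, and a second bulky diene adds far more slowly to the hindered cation than the small allylsilane); capture rather than loss of H1 (excess 16; the styrene from elimination would be twisted out of conjugation by the two ortho methoxy groups); and retention of the trans fusion (no base, no enolisation at C5). The closing dilute acid wash removes only the tertiary silyl ether of 18.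

Step 11
Reactants: 19 (1S,5S,7S,10R)-11-hydroxy-1-[(1S)-3-methyl-1-(2,4,6-trimethoxyphenyl)but-3-en-1-yl]-15-noreudesm-2-en-4-one
Product: 20 (1S,5S,7S,10R)-11-hydroxy-1-[(1S)-3-methyl-1-(2,4,6-trimethoxyphenyl)butyl]-15-noreudesman-4-one
Conditions: H2 (1 atm), Pd/C (10%), EtOAc, rt
Reagents that add atoms: none
Why: Heterogeneous hydrogenation of the disubstituted enone alkene and the 1,1-disubstituted side-chain alkene; no stereocentre is created, and the aryl ethers, ketone and tertiary alcohol are inert.

Step 12
Reactants: 20 (1S,5S,7S,10R)-11-hydroxy-1-[(1S)-3-methyl-1-(2,4,6-trimethoxyphenyl)butyl]-15-noreudesman-4-one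
Product: 21 (1S,4R,5S,7S,10R)-1-[(1S)-3-methyl-1-(2,4,6-trimethoxyphenyl)butyl]eudesmane-4,11-diol
Conditions: MeLi (4 equiv), CeCl3 (4 equiv), THF, −78 °C; aq. NH4Cl
Reagents that add atoms: methyllithium [Li]C
Why: Organocerium 1,2-addition, which suppresses enolisation toward C5; the axial trajectory is blocked by the 1,3-diaxial C14 methyl, so methyl should enter equatorially and give the axial hydroxyl cis to C14, that is (4R).

Step 13
Reactants: 21 (1S,4R,5S,7S,10R)-1-[(1S)-3-methyl-1-(2,4,6-trimethoxyphenyl)butyl]eudesmane-4,11-diol
Product: 23 5-[(1S)-1-[(1S,4R,5S,7S,10R)-4,11-dihydroxyeudesman-1-yl]-3-methylbutyl]-2,4,6-trimethoxybenzene-1,3-dicarbaldehyde, via lithium hemiaminal 22 (not isolated)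
Conditions: n-BuLi (3.2 equiv), TMEDA, THF, 0 °C; DMF (1.0 equiv), −78 °C; n-BuLi (1.5 equiv), −78 to 0 °C; DMF (excess); dil. HCl
Reagents that add atoms: N,N-dimethylformamide CN(C)C=O
Why: Directed ortho-lithiation and formylation: each free ring position lies between two methoxy groups; the first formyl is held as its lithium α-(dimethylamino)alkoxide 22, which is inert to n-BuLi, so the second position can be lithiated and formylated in the same flask. The tertiary alkoxides are spectators.

Step 14
Reactants: 23 5-[(1S)-1-[(1S,4R,5S,7S,10R)-4,11-dihydroxyeudesman-1-yl]-3-methylbutyl]-2,4,6-trimethoxybenzene-1,3-dicarbaldehyde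
Product: 24 5-[(1S)-1-[(1S,4R,5S,7S,10R)-4,11-dihydroxyeudesman-1-yl]-3-methylbutyl]-2,4,6-trihydroxybenzene-1,3-dicarbaldehyde (target)
Conditions: NaSEt (12 equiv), DMF, 120 °C; then aq. HCl to pH 3, 0 °C
Reagents that add atoms: none
Why: SN2 O-demethylation by thiolate; every methoxy group is ortho or para to a formyl group, which makes its phenoxide a good leaving group, and the basic medium cannot ionise the tertiary alcohols.

## Compound list

1 | (S)-(+)-carvone, (5S)-2-methyl-5-(prop-1-en-2-yl)cyclohex-2-en-1-one | CC1=CC[C@@H](CC1=O)C(C)=C | starting material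
2 | (2S,5S)-2-methyl-5-(prop-1-en-2-yl)cyclohexan-1-one | C[C@H]1CC[C@@H](CC1=O)C(C)=C | intermediate
3 | (2S,5S)-5-(2-hydroxypropan-2-yl)-2-methylcyclohexan-1-one | C[C@H]1CC[C@@H](CC1=O)C(C)(C)O | intermediate
4 | N,2-dimethoxy-N-methylacetamide | COCC(=O)N(C)OC | starting material
5 | 1-methoxybut-3-en-2-one | COCC(=O)C=C | intermediate
6 | N-[(1S)-1-phenylethyl]ketimine of 3 (C2 epimers, in equilibrium with the secondary enamine) | CC1CC[C@@H](CC1=N[C@@H](C)c1ccccc1)C(C)(C)O | intermediate
7 | N-[(1S)-1-phenylethyl]imine (at the ring carbonyl) of 8 | COCC(=O)CC[C@@]1(C)CC[C@@H](CC1=N[C@@H](C)c1ccccc1)C(C)(C)O | intermediate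
8 | (2R,5S)-5-(2-hydroxypropan-2-yl)-2-(4-methoxy-3-oxobutyl)-2-methylcyclohexan-1-one | COCC(=O)CC[C@@]1(C)CC[C@@H](CC1=O)C(C)(C)O | intermediate
9 | (4aR,7S)-7-(2-hydroxypropan-2-yl)-1-methoxy-4a-methyl-4,4a,5,6,7,8-hexahydronaphthalen-2(3H)-one | C1CC(=O)C(OC)=C2C[C@@H](C(C)(C)O)CC[C@]12C | intermediate
10 | 4-methylbenzenesulfonohydrazone of 9 at C3 | C1CC(=NNS(=O)(=O)c3ccc(C)cc3)C(OC)=C2C[C@@H](C(C)(C)O)CC[C@]12C | intermediate
11 | (7S,10R)-4-methoxy-15-noreudesma-2,4-dien-11-ol | C1C=CC(OC)=C2C[C@@H](C(C)(C)O)CC[C@]12C | intermediate
12 | (5S,7S,10R)-11-hydroxy-15-noreudesm-2-en-4-one, (4aR,7S,8aS)-7-(2-hydroxypropan-2-yl)-4a-methyl-4a,5,6,7,8,8a-hexahydronaphthalen-1(4H)-one | C1C=CC(=O)[C@H]2C[C@@H](C(C)(C)O)CC[C@]12C | intermediate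
13 | (5S,7S,10R)-4,11-bis(trimethylsilyloxy)-15-noreudesma-1,3-diene | C1=CC=C(O[Si](C)(C)C)[C@H]2C[C@@H](C(C)(C)O[Si](C)(C)C)CC[C@]12C | intermediate
14 | 2,4,6-trimethoxybenzaldehyde | COc1cc(OC)c(C=O)c(OC)c1 | starting material
15 | 2-(dimethoxymethyl)-1,3,5-trimethoxybenzene | COC(OC)c1c(OC)cc(OC)cc1OC | intermediate
16 | trimethyl(2-methylprop-2-en-1-yl)silane | CC(=C)C[Si](C)(C)C | starting material
17 | 1-[methoxy(2,4,6-trimethoxyphenyl)methyl]-11-(trimethylsilyloxy)-15-noreudesm-2-en-4-one, C1 substituent trans to C14, both C9' epimers | COC(c1c(OC)cc(OC)cc1OC)[C@@H]1C=CC(=O)[C@H]2C[C@@H](C(C)(C)O[Si](C)(C)C)CC[C@]12C | intermediate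
18 | 11-O-trimethylsilyl ether of 19 | CC(=C)C[C@H](c1c(OC)cc(OC)cc1OC)[C@@H]1C=CC(=O)[C@H]2C[C@@H](C(C)(C)O[Si](C)(C)C)CC[C@]12C | intermediate
19 | (1S,5S,7S,10R)-11-hydroxy-1-[(1S)-3-methyl-1-(2,4,6-trimethoxyphenyl)but-3-en-1-yl]-15-noreudesm-2-en-4-one | CC(=C)C[C@H](c1c(OC)cc(OC)cc1OC)[C@@H]1C=CC(=O)[C@H]2C[C@@H](C(C)(C)O)CC[C@]12C | intermediate
20 | (1S,5S,7S,10R)-11-hydroxy-1-[(1S)-3-methyl-1-(2,4,6-trimethoxyphenyl)butyl]-15-noreudesman-4-one | CC(C)C[C@H](c1c(OC)cc(OC)cc1OC)[C@@H]1CCC(=O)[C@H]2C[C@@H](C(C)(C)O)CC[C@]12C | intermediate
21 | (1S,4R,5S,7S,10R)-1-[(1S)-3-methyl-1-(2,4,6-trimethoxyphenyl)butyl]eudesmane-4,11-diol | CC(C)C[C@H](c1c(OC)cc(OC)cc1OC)[C@@H]1CC[C@@](C)(O)[C@H]2C[C@@H](C(C)(C)O)CC[C@]12C | intermediate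
22 | trilithium salt of the mono-adduct: 4,11-dialkoxide of 21 carrying a lithium (dimethylamino)methanolate group on one free ring position | CC(C)C[C@H](c1c(OC)cc(OC)c(C(O[Li])N(C)C)c1OC)[C@@H]1CC[C@@](C)(O[Li])[C@H]2C[C@@H](C(C)(C)O[Li])CC[C@]12C | intermediate
23 | 5-[(1S)-1-[(1S,4R,5S,7S,10R)-4,11-dihydroxyeudesman-1-yl]-3-methylbutyl]-2,4,6-trimethoxybenzene-1,3-dicarbaldehyde | CC(C)C[C@H](c1c(OC)c(C=O)c(OC)c(C=O)c1OC)[C@@H]1CC[C@@](C)(O)[C@H]2C[C@@H](C(C)(C)O)CC[C@]12C | intermediate
24 | 5-[(1S)-1-[(1S,4R,5S,7S,10R)-4,11-dihydroxyeudesman-1-yl]-3-methylbutyl]-2,4,6-trihydroxybenzene-1,3-dicarbaldehyde (CNP0409870.3) | CC(C)C[C@H](c1c(O)c(C=O)c(O)c(C=O)c1O)[C@@H]1CC[C@@](C)(O)[C@H]2C[C@@H](C(C)(C)O)CC[C@]12C | target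

## Step count and least certain steps

Total step count: 14. Longest linear sequence: 12 steps (1, 2, 4 to 8, 10 to 14); steps 3 and 9 are side branches.

**Step 10 (key step).** The most likely failures are poor facial discrimination at the planar C9' cation, since the conformational lock rests on a model, and loss of H1 from that cation to a styrene in competition with capture by the allylsilane. The fallback changes the order in which the two groups reach C9'. It sets out from 14 and 13 and comes back at 20.
- Isobutylmagnesium bromide would add to 14 to give racemic 3-methyl-1-(2,4,6-trimethoxyphenyl)butan-1-ol F1.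
- F1 would be ionised with BF3·OEt2 at −78 °C in the presence of 13; γ-alkylation at C1 and a dilute acid wash would give the isobutyl enone F2 as a pair of C9' epimers.
- The C9' stereocentre then arises from the mutual approach of two prochiral partners, an element independent of the one in step 10. The (9'S) epimer would be separated and hydrogenated under the conditions of step 11 to 20.

**Step 7.** Deprotonation of the hydrazone dianion toward C6 instead of C2 would give the 3,5-diene and, after hydrolysis, the 5-en-4-one; equilibration at C5 to the trans fusion may also be incomplete. The fallback avoids the vinyl anion. It sets out from 9 and comes back at 12.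
- NaBH4 with CeCl3 would reduce 9 to the allylic alcohol F3.
- Dilute HCl would hydrolyse the enol ether of F3 to the trans-fused 3-hydroxy-4-ketone F4.
- Methanesulfonyl chloride and Et3N would give the mesylate F5, and LiBr with Li2CO3 in hot DMF would eliminate it toward C2 to give 12.

**Step 13.** The second lithiation may stall once the first hemiaminal alkoxide is in place, or that hemiaminal may collapse and the freed aldehyde take up n-BuLi. The fallback replaces C–H lithiation by halogen–lithium exchange. It sets out from 21 and comes back at 23.
- N-Bromosuccinimide (2 equiv, MeCN, 0 °C) would give the dibromide F6.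
- One bromine–lithium exchange with n-BuLi at −78 °C and DMF would give the bromo aldehyde F7.
- The aldehyde of F7 would be masked in the flask as the lithium hemiaminal of N,N,N'-trimethylethylenediamine; a second exchange and DMF would give 23.

**Step 14.** Each phenoxide formed deactivates the ring toward further nucleophilic dealkylation, so the reaction may stall after one or two demethylations, and the temperature needed may damage the aldehydes. The fallback reverses the last two operations. It sets out from 21 and comes back at 24.
- NaSEt in DMF at 150 °C, with no aldehyde present, would demethylate 21 to the alkylphloroglucinol F8.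
- Vilsmeier–Haack formylation of F8 (POCl3, DMF, EtOAc, 0 °C; aqueous NaOAc), the standard double formylation of alkylphloroglucinols, would give 24. Any formate formed on a tertiary alcohol would be removed with K2CO3 in MeOH.

## Further compounds

F1 | step 10 | 3-methyl-1-(2,4,6-trimethoxyphenyl)butan-1-ol (racemic) | CC(C)CC(O)c1c(OC)cc(OC)cc1OC
F2 | step 10 | 11-hydroxy-1-[3-methyl-1-(2,4,6-trimethoxyphenyl)butyl]-15-noreudesm-2-en-4-one, C1 substituent trans to C14, both C9' epimers | CC(C)CC(c1c(OC)cc(OC)cc1OC)[C@@H]1C=CC(=O)[C@H]2C[C@@H](C(C)(C)O)CC[C@]12C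
F3 | step 7 | (7S,10R)-4-methoxy-15-noreudesm-4-ene-3,11-diol, both C3 epimers | C1CC(O)C(OC)=C2C[C@@H](C(C)(C)O)CC[C@]12C
F4 | step 7 | (5S,7S,10R)-3,11-dihydroxy-15-noreudesman-4-one, both C3 epimers | C1CC(O)C(=O)[C@H]2C[C@@H](C(C)(C)O)CC[C@]12C
F5 | step 7 | 3-O-methanesulfonate of F4 | C1CC(OS(C)(=O)=O)C(=O)[C@H]2C[C@@H](C(C)(C)O)CC[C@]12C
F6 | step 13 | (1S,4R,5S,7S,10R)-1-[(1S)-1-(3,5-dibromo-2,4,6-trimethoxyphenyl)-3-methylbutyl]eudesmane-4,11-diol | CC(C)C[C@H](c1c(OC)c(Br)c(OC)c(Br)c1OC)[C@@H]1CC[C@@](C)(O)[C@H]2C[C@@H](C(C)(C)O)CC[C@]12C
F7 | step 13 | 3-bromo-5-[(1S)-1-[(1S,4R,5S,7S,10R)-4,11-dihydroxyeudesman-1-yl]-3-methylbutyl]-2,4,6-trimethoxybenzaldehyde | CC(C)C[C@H](c1c(OC)c(Br)c(OC)c(C=O)c1OC)[C@@H]1CC[C@@](C)(O)[C@H]2C[C@@H](C(C)(C)O)CC[C@]12C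
F8 | step 14 | 2-[(1S)-1-[(1S,4R,5S,7S,10R)-4,11-dihydroxyeudesman-1-yl]-3-methylbutyl]benzene-1,3,5-triol | CC(C)C[C@H](c1c(O)cc(O)cc1O)[C@@H]1CC[C@@](C)(O)[C@H]2C[C@@H](C(C)(C)O)CC[C@]12C
A1 | alternative 1 | 1-(3-methylbutanoyl)eudesmane-4,11-diol, acyl group trans to C14, ring configuration as in 24 | CC(C)CC(=O)[C@@H]1CC[C@@](C)(O)[C@H]2C[C@@H](C(C)(C)O)CC[C@]12C
A2 | alternative 1 | 1-[1-hydroxy-3-methyl-1-(2,4,6-trimethoxyphenyl)butyl]eudesmane-4,11-diol, both C9' epimers | CC(C)CC(O)(c1c(OC)cc(OC)cc1OC)[C@@H]1CC[C@@](C)(O)[C@H]2C[C@@H](C(C)(C)O)CC[C@]12C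
A3 | alternative 2 | 2-[(1S,3E,7E)-4,8-dimethylcyclodeca-3,7-dien-1-yl]propan-2-ol, (7S)-hedycaryol | C/C1=C\CC/C(C)=C/C[C@@H](C(C)(C)O)CC1
A4 | alternative 2 | ortho-quinone methide: 3,5-diformyl-4,6-dihydroxy-2-(3-methylbutylidene)cyclohexa-3,5-dien-1-one | CC(C)CC=C1C(=O)C(C=O)=C(O)C(C=O)=C1O
A5 | alternative 2 | C1,C4-bis-epimer of 24 (C1 substituent cis to C14, 4-hydroxyl trans to C14; C9' not defined) | CC(C)CC(c1c(O)c(C=O)c(O)c(C=O)c1O)[C@H]1CC[C@](C)(O)[C@H]2C[C@@H](C(C)(C)O)CC[C@]12C
A6 | alternative 3 | tert-butyldimethyl[(2E)-penta-2,4-dien-1-yloxy]silane | C=C/C=C/CO[Si](C)(C)C(C)(C)C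
A7 | alternative 3 | cis-fused endo adduct: 1-[(tert-butyldimethylsilyloxy)methyl]-10-methyl-7-(prop-1-en-2-yl)-2-octalin-9-one, C1 substituent trans to C14, H5 cis to C14 | CC(C)(C)[Si](C)(C)OC[C@@H]1C=CC[C@@H]2C[C@@H](C(C)=C)CC(=O)[C@]12C
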